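**Retrosynthetic overview**
- The target is (2S)-naringenin joined through C8 to C8'' of apigenin. The strategy rests on the benzo ring of the flavone half (C4a'', C5''–C8'', C8a''), a phloroglucinol ring whose C8'' carries the other arene between O7'' and O1''.
- Key disconnection: this ring is cut into an aryl siloxyalkyne (C8'', C7'') and a 3-alkoxycyclobutenone (C8a'', C4a'', C5'', C6''). Their benzannulation makes C8''–C8a'' and C6''–C7'', so the crowded biaryl bond is present from the start as an aryl–alkyne bond and O1'' is the only free hydroxyl.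
- Protecting groups: benzyl on the cyclobutenone oxygen (O5'') and on O5/O7, allyl on the future O1, silyl (later exchanged for benzyl) on O7''. The end is then one hydrogenolysis, and no Lewis acid or base meets C2.
- Ring order: flavone benzo ring (benzannulation), then the flavone pyranone ring (ortho-formylation at C4a'', arylacetylide addition, oxidation, 6-endo oxa-Michael), then a 2-unsubstituted chromone ring on O1/C4a of the other arene by the same three operations.
- C2 is set by rhodium-catalysed asymmetric conjugate addition of the arylboronic acid to that chromone, followed by global debenzylation.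

Key step: step 6

Assumption: the C8–C8'' axis carries four ortho substituents and its configuration is not defined in the target, so only C2 is controlled and the axial isomers are carried as a mixture.

**Step 1**
Reactants: 1 2,4,6-trihydroxybenzaldehyde; 2 benzyl bromide
Product: 3 2,4-bis(benzyloxy)-6-hydroxybenzaldehyde
Conditions: BnBr (2.1 equiv), K2CO3 (2.2 equiv), DMF, 0 °C to rt
Reagents that add atoms: benzyl bromide, BrCc1ccccc1
Why: Williamson etherification, in which the para hydroxyl and one ortho hydroxyl react while the last hydroxyl, hydrogen-bonded to the aldehyde, is the least nucleophilic and should stay free.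

**Step 2**
Reactants: 3 2,4-bis(benzyloxy)-6-hydroxybenzaldehyde; 4 allyl bromide
Product: 5 2-(allyloxy)-4,6-bis(benzyloxy)benzaldehyde
Conditions: allyl bromide (1.5 equiv), K2CO3, DMF, 50 °C
Reagents that add atoms: allyl bromide, C=CCBr
Why: Williamson etherification of the chelated phenol under slightly more forcing conditions puts the one orthogonal group on the oxygen that becomes O1 of the flavanone, so no statistical differentiation of two equal oxygens is needed later.

**Step 3**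
Reactants: 5 2-(allyloxy)-4,6-bis(benzyloxy)benzaldehyde; 6 carbon tetrabromide
Product: 7 1-(allyloxy)-3,5-bis(benzyloxy)-2-(2,2-dibromovinyl)benzene
Conditions: CBr4, PPh3, Zn dust (2 equiv each, premixed), CH2Cl2, rt; then 5
Reagents that add atoms: carbon tetrabromide, BrC(Br)(Br)Br
Why: Corey–Fuchs dibromo-olefination with the ylide Ph3P=CBr2, which is small and reactive enough for an electron-rich, di-ortho-substituted benzaldehyde and leaves allyl and benzyl ethers alone.

**Step 4**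
Reactants: 7 1-(allyloxy)-3,5-bis(benzyloxy)-2-(2,2-dibromovinyl)benzene; 8 tert-butyl hydroperoxide; 9 triisopropylsilyl trifluoromethanesulfonate
Product: 12 [2-(allyloxy)-4,6-bis(benzyloxy)phenyl]ethynyl triisopropylsilyl ether, via lithium arylacetylide 10 (not isolated), via lithium ynolate 11 (not isolated)
Conditions: n-BuLi (2.05 equiv), THF, −78 °C; then t-BuOOLi (1.1 equiv, premixed from anhydrous t-BuOOH and LiN(SiMe3)2 in THF at −78 °C), −78 to 0 °C; then i-Pr3SiOTf (1.2 equiv), −78 to 0 °C; pentane, aq. NaHCO3 wash; filtration through Et3N-deactivated silica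
Reagents that add atoms: tert-butyl hydroperoxide, CC(C)(C)OO; triisopropylsilyl trifluoromethanesulfonate, CC(C)[Si](OS(=O)(=O)C(F)(F)F)(C(C)C)C(C)C
Why: the second stage of the Corey–Fuchs sequence (bromine–lithium exchange, Fritsch–Buttenberg–Wiechell shift and deprotonation) gives the lithium acetylide, which is not quenched but oxidised in the same flask by lithium tert-butyl peroxide to the ynolate (Julia oxidation) and then silylated on oxygen by the bulky silyl triflate (Kowalski-type ynolate trapping), the 1-bromobutane left by the exchange being inert to acetylide and ynolate below 0 °C, as it is in Kowalski ynolate preparations.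

**Step 5**
Reactants: 13 3-ethoxycyclobut-2-en-1-one; 14 benzyl alcohol
Product: 15 3-(benzyloxy)cyclobut-2-en-1-one
Conditions: BnOH (3 equiv), TsOH·H2O (2 mol %), toluene, 45 °C, 80 mbar
Reagents that add atoms: benzyl alcohol, OCc1ccccc1
Why: acid-catalysed transetherification (addition–elimination at C3) of a vinylogous ester, driven by removal of ethanol; benzyl replaces ethyl so that O5'' is later freed by hydrogenolysis and not by a Lewis acid, which the benzyl and allyl ethers would not survive.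

**Step 6**
Reactants: 12 [2-(allyloxy)-4,6-bis(benzyloxy)phenyl]ethynyl triisopropylsilyl ether; 15 3-(benzyloxy)cyclobut-2-en-1-one
Product: 20 2-[2-(allyloxy)-4,6-bis(benzyloxy)phenyl]-5-(benzyloxy)-3-(triisopropylsilyloxy)phenol, via vinylketene 16 (not isolated), via vinylcyclobutenone 17 (not isolated), via dienylketene 18 (not isolated), via cyclohexadienone 19 (not isolated)
Conditions: 15 (1.3 equiv, in portions), toluene, 100 °C, sealed tube
Reagents that add atoms: 3-(benzyloxy)cyclobut-2-en-1-one, O=C1C=C(OCc2ccccc2)C1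
Why: Four-electron electrocyclic opening of 15 gives vinylketene 16, whose ketene carbon is attacked by the aryl-bearing carbon of the ynol ether in a [2+2] cycloaddition (C8''–C8a'' and C6''–C7'' bonds) to cyclobutenone 17, and reversible opening of 17 gives dienylketene 18. The benzene ring then closes by six-electron electrocyclisation of 18 (C8a''–C4a'' bond, six-membered carbocycle) to dienone 19, which tautomerises to the phenol. The closest known reaction is the Danheiser benzannulation of cyclobutenones with triisopropylsiloxyalkynes to resorcinol monosilyl ethers, here with an alkoxy group on the cyclobutenone and a di-ortho-substituted aryl group on the alkyne. No stereocentre is formed, and the C8–C8'' axis arises without control. The step needs the regiochemistry of the [2+2] addition, which the oxygen lone pair of the siloxyalkyne should secure by making the aryl-bearing carbon the nucleophile, so that the arene lies between the new hydroxyl (O1'') and the siloxy carbon (C7''). It also needs the allyl ether to persist, which should hold because 100 °C is well below the range of the aromatic Claisen rearrangement.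

**Step 7**
Reactants: 20 2-[2-(allyloxy)-4,6-bis(benzyloxy)phenyl]-5-(benzyloxy)-3-(triisopropylsilyloxy)phenol; 21 paraformaldehyde
Product: 23 3-[2-(allyloxy)-4,6-bis(benzyloxy)phenyl]-6-(benzyloxy)-2-hydroxy-4-(triisopropylsilyloxy)benzaldehyde, via hydroxymethylphenol 22 (not isolated)
Conditions: MgCl2 (2 equiv), Et3N (4 equiv), (CH2O)n (6 equiv), THF, reflux; cold 1 M HCl wash
Reagents that add atoms: paraformaldehyde (formaldehyde), C=O
Why: Casnati–Skattebøl ortho-formylation, in which the magnesium phenoxide delivers formaldehyde only to the free ortho carbon C4a'' (the other ortho carbon is the biaryl carbon) and a second formaldehyde oxidises the benzylic alkoxide by hydride transfer.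

**Step 8**
Reactants: 23 3-[2-(allyloxy)-4,6-bis(benzyloxy)phenyl]-6-(benzyloxy)-2-hydroxy-4-(triisopropylsilyloxy)benzaldehyde; 24 1-(benzyloxy)-4-ethynylbenzene
Product: 25 1-{3-[2-(allyloxy)-4,6-bis(benzyloxy)phenyl]-6-(benzyloxy)-2-hydroxy-4-(triisopropylsilyloxy)phenyl}-3-[4-(benzyloxy)phenyl]prop-2-yn-1-ol
Conditions: 24 (3.5 equiv), n-BuLi (3.3 equiv), THF, −78 °C; then 23, −78 to 0 °C; aq. NH4Cl; crude product used directly
Reagents that add atoms: 1-(benzyloxy)-4-ethynylbenzene, C#Cc1ccc(OCc2ccccc2)cc1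
Why: 1,2-addition of a lithium acetylide to the aldehyde, with excess reagent taking up the phenol proton; the new carbinol centre is not controlled and is removed in the next step.

**Step 9**
Reactants: 25 1-{3-[2-(allyloxy)-4,6-bis(benzyloxy)phenyl]-6-(benzyloxy)-2-hydroxy-4-(triisopropylsilyloxy)phenyl}-3-[4-(benzyloxy)phenyl]prop-2-yn-1-ol
Product: 27 8-[2-(allyloxy)-4,6-bis(benzyloxy)phenyl]-5-(benzyloxy)-2-[4-(benzyloxy)phenyl]-7-(triisopropylsilyloxy)-4H-chromen-4-one, via ynone 26 (not isolated)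
Conditions: MnO2 (15 equiv), CH2Cl2, rt; filter, concentrate; DMAP (0.3 equiv), DMF, 40 °C
Reagents that add atoms: none
Why: MnO2 oxidation of the benzylic propargylic alcohol gives the o-hydroxyaryl ynone, and nucleophilic catalysis by DMAP closes the pyranone ring by 6-endo-dig oxa-Michael addition, the known way to steer such ynones to flavones and away from 5-exo aurones.

**Step 10**
Reactants: 27 8-[2-(allyloxy)-4,6-bis(benzyloxy)phenyl]-5-(benzyloxy)-2-[4-(benzyloxy)phenyl]-7-(triisopropylsilyloxy)-4H-chromen-4-one; 2 benzyl bromide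
Product: 29 8-[2-(allyloxy)-4,6-bis(benzyloxy)phenyl]-5,7-bis(benzyloxy)-2-[4-(benzyloxy)phenyl]-4H-chromen-4-one, via caesium phenoxide 28 (not isolated)
Conditions: CsF (2 equiv), BnBr (1.5 equiv), DMF, rt
Reagents that add atoms: benzyl bromide, BrCc1ccccc1
Why: one-pot desilylative Williamson etherification, in which fluoride cleaves the silyl ether para to the pyranone carbonyl and the phenoxide is benzylated in the same flask; this removes the only base-labile group before the second magnesium and Grignard sequence.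

**Step 11**
Reactants: 29 8-[2-(allyloxy)-4,6-bis(benzyloxy)phenyl]-5,7-bis(benzyloxy)-2-[4-(benzyloxy)phenyl]-4H-chromen-4-one
Product: 30 5,7-bis(benzyloxy)-8-[2,4-bis(benzyloxy)-6-hydroxyphenyl]-2-[4-(benzyloxy)phenyl]-4H-chromen-4-one
Conditions: Pd(PPh3)4 (5 mol %), morpholine (5 equiv), THF, rt
Reagents that add atoms: none
Why: Tsuji–Trost deallylation, in which zerovalent palladium ionises the allyl aryl ether and morpholine traps the allyl complex, leaving benzyl ethers and the flavone untouched.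

**Step 12**
Reactants: 30 5,7-bis(benzyloxy)-8-[2,4-bis(benzyloxy)-6-hydroxyphenyl]-2-[4-(benzyloxy)phenyl]-4H-chromen-4-one; 21 paraformaldehyde
Product: 32 4,6-bis(benzyloxy)-3-{5,7-bis(benzyloxy)-2-[4-(benzyloxy)phenyl]-4-oxo-4H-chromen-8-yl}-2-hydroxybenzaldehyde, via hydroxymethylphenol 31 (not isolated)
Conditions: MgCl2 (2 equiv), Et3N (4 equiv), (CH2O)n (6 equiv), THF, reflux; 1 M HCl wash
Reagents that add atoms: paraformaldehyde (formaldehyde), C=O
Why: Casnati–Skattebøl ortho-formylation of the only free phenol at its only free ortho carbon (C4a), which fixes the position of the flavanone carbonyl carbon without any Friedel–Crafts regiochemistry question.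

**Step 13**
Reactants: 32 4,6-bis(benzyloxy)-3-{5,7-bis(benzyloxy)-2-[4-(benzyloxy)phenyl]-4-oxo-4H-chromen-8-yl}-2-hydroxybenzaldehyde; 33 ethynylmagnesium bromide
Product: 34 5,7-bis(benzyloxy)-8-[4,6-bis(benzyloxy)-2-hydroxy-3-(1-hydroxyprop-2-yn-1-yl)phenyl]-2-[4-(benzyloxy)phenyl]-4H-chromen-4-one
Conditions: HC≡CMgBr (4 equiv), THF, −40 to 0 °C; aq. NH4Cl; crude product used directly
Reagents that add atoms: ethynylmagnesium bromide, C#C[Mg]Br
Why: Grignard 1,2-addition to the aldehyde, which at low temperature should be far more electrophilic than the flavone carbonyl (a vinylogous ester flanked by the 5''-benzyloxy group); the carbinol centre is not controlled and is removed in the next step.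

**Step 14**
Reactants: 34 5,7-bis(benzyloxy)-8-[4,6-bis(benzyloxy)-2-hydroxy-3-(1-hydroxyprop-2-yn-1-yl)phenyl]-2-[4-(benzyloxy)phenyl]-4H-chromen-4-one
Product: 36 5,7-bis(benzyloxy)-8-[5,7-bis(benzyloxy)-4-oxo-4H-chromen-8-yl]-2-[4-(benzyloxy)phenyl]-4H-chromen-4-one, via ynone 35 (not isolated)
Conditions: MnO2 (15 equiv), CH2Cl2, rt; filter, concentrate; DMAP (0.2 equiv), DMF, rt
Reagents that add atoms: none
Why: MnO2 oxidation to the terminal o-hydroxyaryl ynone followed by DMAP-catalysed 6-endo-dig oxa-Michael addition gives the 2-unsubstituted chromone, as in step 9.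

**Step 15**
Reactants: 36 5,7-bis(benzyloxy)-8-[5,7-bis(benzyloxy)-4-oxo-4H-chromen-8-yl]-2-[4-(benzyloxy)phenyl]-4H-chromen-4-one; 37 4-(benzyloxy)phenylboronic acid
Product: 38 (2S)-5,7-bis(benzyloxy)-8-{5,7-bis(benzyloxy)-2-[4-(benzyloxy)phenyl]-4-oxo-4H-chromen-8-yl}-2-[4-(benzyloxy)phenyl]chroman-4-one
Conditions: [Rh(OH)(cod)]2 (2.5 mol %), (S)-2,2'-bis[bis(3,4,5-trifluorophenyl)phosphino]-6,6'-dimethoxy-1,1'-biphenyl (6 mol %), 37 (4 equiv), CH2Cl2–H2O (10:1), 30 °C
Reagents that add atoms: 4-(benzyloxy)phenylboronic acid, OB(O)c1ccc(OCc2ccccc2)cc1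
Why: Hayashi–Miyaura asymmetric 1,4-addition of an arylboronic acid to a chromone, known for 5,7-dioxygenated chromones with this electron-poor bisphosphine; C2 is set by the catalyst, the aryl–rhodium species adding to the Re face of C2 under the (S)-ligand (sense taken from the model for cyclohex-2-enone, the antipodal ligand being used if a model chromone shows the opposite sense), while the 2-aryl pyranone of the flavone half is a β,β-disubstituted acceptor and should not react.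

**Step 16**
Reactants: 38 (2S)-5,7-bis(benzyloxy)-8-{5,7-bis(benzyloxy)-2-[4-(benzyloxy)phenyl]-4-oxo-4H-chromen-8-yl}-2-[4-(benzyloxy)phenyl]chroman-4-one
Product: 39 (2S)-5,7-dihydroxy-8-[5,7-dihydroxy-2-(4-hydroxyphenyl)-4-oxo-4H-chromen-8-yl]-2-(4-hydroxyphenyl)chroman-4-one
Conditions: H2 (1 atm), 10% Pd/C, EtOAc–MeOH (1:1), rt; stopped at complete debenzylation
Reagents that add atoms: none
Why: hydrogenolysis of six aryl benzyl ethers under neutral conditions, so that C2 (labile to base through retro-oxa-Michael opening) should keep its configuration, while the flavone double bond and the C2–O1 bond are reduced more slowly than primary benzyl ethers.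

**Compound list**
1 | 2,4,6-trihydroxybenzaldehyde | O=Cc1c(O)cc(O)cc1O | starting material
2 | benzyl bromide | BrCc1ccccc1 | starting material
3 | 2,4-bis(benzyloxy)-6-hydroxybenzaldehyde | O=Cc1c(O)cc(OCc2ccccc2)cc1OCc1ccccc1 | intermediate
4 | allyl bromide | C=CCBr | starting material
5 | 2-(allyloxy)-4,6-bis(benzyloxy)benzaldehyde | O=Cc1c(OCC=C)cc(OCc2ccccc2)cc1OCc1ccccc1 | intermediate
6 | carbon tetrabromide | BrC(Br)(Br)Br | starting material
7 | 1-(allyloxy)-3,5-bis(benzyloxy)-2-(2,2-dibromovinyl)benzene | BrC(Br)=Cc1c(OCC=C)cc(OCc2ccccc2)cc1OCc1ccccc1 | intermediate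
8 | tert-butyl hydroperoxide | CC(C)(C)OO | starting material
9 | triisopropylsilyl trifluoromethanesulfonate | CC(C)[Si](OS(=O)(=O)C(F)(F)F)(C(C)C)C(C)C | starting material
10 | lithium [2-(allyloxy)-4,6-bis(benzyloxy)phenyl]acetylide | [Li]C#Cc1c(OCC=C)cc(OCc2ccccc2)cc1OCc1ccccc1 | intermediate
11 | lithium [2-(allyloxy)-4,6-bis(benzyloxy)phenyl]ethynolate | [Li]OC#Cc1c(OCC=C)cc(OCc2ccccc2)cc1OCc1ccccc1 | intermediate
12 | [2-(allyloxy)-4,6-bis(benzyloxy)phenyl]ethynyl triisopropylsilyl ether | CC(C)[Si](OC#Cc1c(OCC=C)cc(OCc2ccccc2)cc1OCc1ccccc1)(C(C)C)C(C)C | intermediate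
13 | 3-ethoxycyclobut-2-en-1-one | CCOC1=CC(=O)C1 | starting material
14 | benzyl alcohol | OCc1ccccc1 | starting material
15 | 3-(benzyloxy)cyclobut-2-en-1-one | O=C1C=C(OCc2ccccc2)C1 | intermediate
16 | 3-(benzyloxy)buta-1,3-dien-1-one | C=C(OCc1ccccc1)C=C=O | intermediate
17 | 2-[2-(allyloxy)-4,6-bis(benzyloxy)phenyl]-4-[1-(benzyloxy)vinyl]-3-(triisopropylsilyloxy)cyclobut-2-en-1-one (racemic) | O=C1C(c2c(OCC=C)cc(OCc3ccccc3)cc2OCc2ccccc2)=C(O[Si](C(C)C)(C(C)C)C(C)C)C1C(=C)OCc1ccccc1 | intermediate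
18 | 2-[2-(allyloxy)-4,6-bis(benzyloxy)phenyl]-5-(benzyloxy)-3-(triisopropylsilyloxy)hexa-1,3,5-trien-1-one (ketene carbon and vinyl group cis) | O=C=C(c1c(OCC=C)cc(OCc2ccccc2)cc1OCc1ccccc1)/C(O[Si](C(C)C)(C(C)C)C(C)C)=C\C(=C)OCc1ccccc1 | intermediate
19 | 2-[2-(allyloxy)-4,6-bis(benzyloxy)phenyl]-5-(benzyloxy)-3-(triisopropylsilyloxy)cyclohexa-2,4-dien-1-one | O=C1CC(OCc2ccccc2)=CC(O[Si](C(C)C)(C(C)C)C(C)C)=C1c1c(OCC=C)cc(OCc2ccccc2)cc1OCc1ccccc1 | intermediate
20 | 2-[2-(allyloxy)-4,6-bis(benzyloxy)phenyl]-5-(benzyloxy)-3-(triisopropylsilyloxy)phenol | Oc1cc(OCc2ccccc2)cc(O[Si](C(C)C)(C(C)C)C(C)C)c1-c1c(OCC=C)cc(OCc2ccccc2)cc1OCc1ccccc1 | intermediate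
21 | paraformaldehyde (source of formaldehyde) | C=O | starting material
22 | 2-[2-(allyloxy)-4,6-bis(benzyloxy)phenyl]-5-(benzyloxy)-6-(hydroxymethyl)-3-(triisopropylsilyloxy)phenol | OCc1c(O)c(-c2c(OCC=C)cc(OCc3ccccc3)cc2OCc2ccccc2)c(O[Si](C(C)C)(C(C)C)C(C)C)cc1OCc1ccccc1 | intermediate
23 | 3-[2-(allyloxy)-4,6-bis(benzyloxy)phenyl]-6-(benzyloxy)-2-hydroxy-4-(triisopropylsilyloxy)benzaldehyde | O=Cc1c(O)c(-c2c(OCC=C)cc(OCc3ccccc3)cc2OCc2ccccc2)c(O[Si](C(C)C)(C(C)C)C(C)C)cc1OCc1ccccc1 | intermediate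
24 | 1-(benzyloxy)-4-ethynylbenzene | C#Cc1ccc(OCc2ccccc2)cc1 | starting material
25 | 1-{3-[2-(allyloxy)-4,6-bis(benzyloxy)phenyl]-6-(benzyloxy)-2-hydroxy-4-(triisopropylsilyloxy)phenyl}-3-[4-(benzyloxy)phenyl]prop-2-yn-1-ol (carbinol centre uncontrolled) | OC(C#Cc1ccc(OCc2ccccc2)cc1)c1c(O)c(-c2c(OCC=C)cc(OCc3ccccc3)cc2OCc2ccccc2)c(O[Si](C(C)C)(C(C)C)C(C)C)cc1OCc1ccccc1 | intermediate
26 | 1-{3-[2-(allyloxy)-4,6-bis(benzyloxy)phenyl]-6-(benzyloxy)-2-hydroxy-4-(triisopropylsilyloxy)phenyl}-3-[4-(benzyloxy)phenyl]prop-2-yn-1-one | O=C(C#Cc1ccc(OCc2ccccc2)cc1)c1c(O)c(-c2c(OCC=C)cc(OCc3ccccc3)cc2OCc2ccccc2)c(O[Si](C(C)C)(C(C)C)C(C)C)cc1OCc1ccccc1 | intermediate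
27 | 8-[2-(allyloxy)-4,6-bis(benzyloxy)phenyl]-5-(benzyloxy)-2-[4-(benzyloxy)phenyl]-7-(triisopropylsilyloxy)-4H-chromen-4-one | O=c1cc(-c2ccc(OCc3ccccc3)cc2)oc2c(-c3c(OCC=C)cc(OCc4ccccc4)cc3OCc3ccccc3)c(O[Si](C(C)C)(C(C)C)C(C)C)cc(OCc3ccccc3)c12 | intermediate
28 | caesium 8-[2-(allyloxy)-4,6-bis(benzyloxy)phenyl]-5-(benzyloxy)-2-[4-(benzyloxy)phenyl]-4-oxo-4H-chromen-7-olate | O=c1cc(-c2ccc(OCc3ccccc3)cc2)oc2c(-c3c(OCC=C)cc(OCc4ccccc4)cc3OCc3ccccc3)c([O-])cc(OCc3ccccc3)c12.[Cs+] | intermediate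
29 | 8-[2-(allyloxy)-4,6-bis(benzyloxy)phenyl]-5,7-bis(benzyloxy)-2-[4-(benzyloxy)phenyl]-4H-chromen-4-one | O=c1cc(-c2ccc(OCc3ccccc3)cc2)oc2c(-c3c(OCC=C)cc(OCc4ccccc4)cc3OCc3ccccc3)c(OCc3ccccc3)cc(OCc3ccccc3)c12 | intermediate
30 | 5,7-bis(benzyloxy)-8-[2,4-bis(benzyloxy)-6-hydroxyphenyl]-2-[4-(benzyloxy)phenyl]-4H-chromen-4-one | O=c1cc(-c2ccc(OCc3ccccc3)cc2)oc2c(-c3c(O)cc(OCc4ccccc4)cc3OCc3ccccc3)c(OCc3ccccc3)cc(OCc3ccccc3)c12 | intermediate
31 | 5,7-bis(benzyloxy)-8-[4,6-bis(benzyloxy)-2-hydroxy-3-(hydroxymethyl)phenyl]-2-[4-(benzyloxy)phenyl]-4H-chromen-4-one | O=c1cc(-c2ccc(OCc3ccccc3)cc2)oc2c(-c3c(O)c(CO)c(OCc4ccccc4)cc3OCc3ccccc3)c(OCc3ccccc3)cc(OCc3ccccc3)c12 | intermediate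
32 | 4,6-bis(benzyloxy)-3-{5,7-bis(benzyloxy)-2-[4-(benzyloxy)phenyl]-4-oxo-4H-chromen-8-yl}-2-hydroxybenzaldehyde | O=c1cc(-c2ccc(OCc3ccccc3)cc2)oc2c(-c3c(O)c(C=O)c(OCc4ccccc4)cc3OCc3ccccc3)c(OCc3ccccc3)cc(OCc3ccccc3)c12 | intermediate
33 | ethynylmagnesium bromide | C#C[Mg]Br | starting material
34 | 5,7-bis(benzyloxy)-8-[4,6-bis(benzyloxy)-2-hydroxy-3-(1-hydroxyprop-2-yn-1-yl)phenyl]-2-[4-(benzyloxy)phenyl]-4H-chromen-4-one (carbinol centre uncontrolled) | O=c1cc(-c2ccc(OCc3ccccc3)cc2)oc2c(-c3c(O)c(C(O)C#C)c(OCc4ccccc4)cc3OCc3ccccc3)c(OCc3ccccc3)cc(OCc3ccccc3)c12 | intermediate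
35 | 5,7-bis(benzyloxy)-8-[4,6-bis(benzyloxy)-2-hydroxy-3-propioloylphenyl]-2-[4-(benzyloxy)phenyl]-4H-chromen-4-one | O=c1cc(-c2ccc(OCc3ccccc3)cc2)oc2c(-c3c(O)c(C(=O)C#C)c(OCc4ccccc4)cc3OCc3ccccc3)c(OCc3ccccc3)cc(OCc3ccccc3)c12 | intermediate
36 | 5,7-bis(benzyloxy)-8-[5,7-bis(benzyloxy)-4-oxo-4H-chromen-8-yl]-2-[4-(benzyloxy)phenyl]-4H-chromen-4-one | O=c1ccoc2c(-c3c(OCc4ccccc4)cc(OCc4ccccc4)c4c(=O)cc(-c5ccc(OCc6ccccc6)cc5)oc34)c(OCc3ccccc3)cc(OCc3ccccc3)c12 | intermediate
37 | 4-(benzyloxy)phenylboronic acid | OB(O)c1ccc(OCc2ccccc2)cc1 | starting material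
38 | (2S)-5,7-bis(benzyloxy)-8-{5,7-bis(benzyloxy)-2-[4-(benzyloxy)phenyl]-4-oxo-4H-chromen-8-yl}-2-[4-(benzyloxy)phenyl]chroman-4-one | O=C1C[C@@H](c2ccc(OCc3ccccc3)cc2)Oc2c1c(OCc1ccccc1)cc(OCc1ccccc1)c2-c1c(OCc2ccccc2)cc(OCc2ccccc2)c2c(=O)cc(-c3ccc(OCc4ccccc4)cc3)oc12 | intermediate
39 | (2S)-5,7-dihydroxy-8-[5,7-dihydroxy-2-(4-hydroxyphenyl)-4-oxo-4H-chromen-8-yl]-2-(4-hydroxyphenyl)chroman-4-one | O=C1C[C@@H](c2ccc(O)cc2)Oc2c1c(O)cc(O)c2-c1c(O)cc(O)c2c(=O)cc(-c3ccc(O)cc3)oc12 | target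

**Step count**
Total: 16 steps. Longest linear sequence: 15 steps (steps 1–4 and 6–16); step 5 is a one-step branch.

**Steps most likely to fail**

Step 6 (benzannulation). The cyclobutenone is a vinylogous ester and may open only at temperatures at which the siloxyalkyne isomerises to a silylketene. The electron-rich aryl group also works against the polarisation of the ynol ether, so the [2+2] addition may be slow or lose its orientation. The product phenol may in addition be acylated by the vinylketene. The fallback makes the biaryl bond by Suzuki–Miyaura coupling at the flavone stage; it sets out from 3 and 5 and comes back at 29. From 3, addition of the lithium acetylide of 24 gives 1-[2,4-bis(benzyloxy)-6-hydroxyphenyl]-3-[4-(benzyloxy)phenyl]prop-2-yn-1-ol F1. MnO2 gives the ynone F2, and DMAP in DMF closes it to 5,7-bis(benzyloxy)-2-[4-(benzyloxy)phenyl]-4H-chromen-4-one F3. N-Iodosuccinimide with catalytic CF3CO2H in MeCN should iodinate C8, the position that 5,7-dialkoxyflavones offer to electrophiles, to give the 8-iodoflavone F4. From 5, Pinnick oxidation (NaClO2, NaH2PO4, 2-methylbut-2-ene) gives 2-(allyloxy)-4,6-bis(benzyloxy)benzoic acid F5. Ipso-iododecarboxylation with N-iodosuccinimide in MeCN gives 1-(allyloxy)-3,5-bis(benzyloxy)-2-iodobenzene F6. Iodine–magnesium exchange (i-PrMgCl·LiCl, THF, −20 °C), B(OMe)3 and hydrolysis give [2-(allyloxy)-4,6-bis(benzyloxy)phenyl]boronic acid F7. Coupling of F4 with F7 (Pd(OAc)2, SPhos, K3PO4, toluene, 100 °C) gives 29.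

Step 15 (asymmetric conjugate addition). The 5,7-dialkoxy-8-aryl chromone is a weak and crowded acceptor, so insertion may be slower than protodeboronation. Retro-oxa-Michael opening of the product would erode the enantiomeric purity, and one axial isomer may be mismatched with the catalyst. The fallback takes C2 from an asymmetric ketone reduction and closes the ring by Friedel–Crafts acylation; it sets out from 30 and comes back at 38. Claisen condensation of lithiated tert-butyl acetate with methyl 4-(benzyloxy)benzoate gives tert-butyl 3-[4-(benzyloxy)phenyl]-3-oxopropanoate F8. Noyori transfer hydrogenation (RuCl[(R,R)-TsDPEN](p-cymene), HCO2H–Et3N, the catalyst antipode that gives the R alcohol) gives tert-butyl (3R)-3-[4-(benzyloxy)phenyl]-3-hydroxypropanoate F9. Mitsunobu reaction of 30 with F9 (PPh3, diisopropyl azodicarboxylate, toluene, 0 °C) gives, with inversion, the (3S)-aryl ether F10. CF3CO2H in CH2Cl2 gives the acid F11, oxalyl chloride with catalytic DMF gives the acid chloride F12, and SnCl4 at −78 °C closes the ring at C4a to give 38.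

Step 13 (ethynyl Grignard addition). The Grignard reagent may also add to the flavone carbonyl or to C2'', the chelated magnesium phenoxide aldehyde may react sluggishly, and the electron-rich benzylic alcohol may ionise on work-up. The fallback builds the chromone without an organometallic reagent; it sets out from 30 and comes back at 36, so that steps 12 to 14 are bypassed. 1,4-Diazabicyclo[2.2.2]octane-catalysed oxa-Michael addition of 30 to tert-butyl propiolate (CH2Cl2, rt) gives the tert-butyl (E)-3-aryloxyacrylate F13. CF3CO2H in CH2Cl2 gives the acid F14, and oxalyl chloride with catalytic DMF gives the acid chloride F15. SnCl4 (−78 to 0 °C) equilibrates the enol ether geometry and closes the pyranone ring at C4a by Friedel–Crafts acylation to give 36.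

**Further compounds**
F1 | step 6 | 1-[2,4-bis(benzyloxy)-6-hydroxyphenyl]-3-[4-(benzyloxy)phenyl]prop-2-yn-1-ol | OC(C#Cc1ccc(OCc2ccccc2)cc1)c1c(O)cc(OCc2ccccc2)cc1OCc1ccccc1
F2 | step 6 | 1-[2,4-bis(benzyloxy)-6-hydroxyphenyl]-3-[4-(benzyloxy)phenyl]prop-2-yn-1-one | O=C(C#Cc1ccc(OCc2ccccc2)cc1)c1c(O)cc(OCc2ccccc2)cc1OCc1ccccc1
F3 | step 6 | 5,7-bis(benzyloxy)-2-[4-(benzyloxy)phenyl]-4H-chromen-4-one | O=c1cc(-c2ccc(OCc3ccccc3)cc2)oc2cc(OCc3ccccc3)cc(OCc3ccccc3)c12
F4 | step 6 | 5,7-bis(benzyloxy)-2-[4-(benzyloxy)phenyl]-8-iodo-4H-chromen-4-one | O=c1cc(-c2ccc(OCc3ccccc3)cc2)oc2c(I)c(OCc3ccccc3)cc(OCc3ccccc3)c12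
F5 | step 6 | 2-(allyloxy)-4,6-bis(benzyloxy)benzoic acid | OC(=O)c1c(OCC=C)cc(OCc2ccccc2)cc1OCc1ccccc1
F6 | step 6 | 1-(allyloxy)-3,5-bis(benzyloxy)-2-iodobenzene | Ic1c(OCC=C)cc(OCc2ccccc2)cc1OCc1ccccc1
F7 | step 6 | [2-(allyloxy)-4,6-bis(benzyloxy)phenyl]boronic acid | OB(O)c1c(OCC=C)cc(OCc2ccccc2)cc1OCc1ccccc1
F8 | step 15 | tert-butyl 3-[4-(benzyloxy)phenyl]-3-oxopropanoate | CC(C)(C)OC(=O)CC(=O)c1ccc(OCc2ccccc2)cc1
F9 | step 15 | tert-butyl (3R)-3-[4-(benzyloxy)phenyl]-3-hydroxypropanoate | CC(C)(C)OC(=O)C[C@@H](O)c1ccc(OCc2ccccc2)cc1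
F10 | step 15 | tert-butyl (3S)-3-[4-(benzyloxy)phenyl]-3-(3,5-bis(benzyloxy)-2-{5,7-bis(benzyloxy)-2-[4-(benzyloxy)phenyl]-4-oxo-4H-chromen-8-yl}phenoxy)propanoate | CC(C)(C)OC(=O)C[C@H](Oc1cc(OCc2ccccc2)cc(OCc2ccccc2)c1-c1c(OCc2ccccc2)cc(OCc2ccccc2)c2c(=O)cc(-c3ccc(OCc4ccccc4)cc3)oc12)c1ccc(OCc2ccccc2)cc1
F11 | step 15 | (3S)-3-[4-(benzyloxy)phenyl]-3-(3,5-bis(benzyloxy)-2-{5,7-bis(benzyloxy)-2-[4-(benzyloxy)phenyl]-4-oxo-4H-chromen-8-yl}phenoxy)propanoic acid | OC(=O)C[C@H](Oc1cc(OCc2ccccc2)cc(OCc2ccccc2)c1-c1c(OCc2ccccc2)cc(OCc2ccccc2)c2c(=O)cc(-c3ccc(OCc4ccccc4)cc3)oc12)c1ccc(OCc2ccccc2)cc1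
F12 | step 15 | (3S)-3-[4-(benzyloxy)phenyl]-3-(3,5-bis(benzyloxy)-2-{5,7-bis(benzyloxy)-2-[4-(benzyloxy)phenyl]-4-oxo-4H-chromen-8-yl}phenoxy)propanoyl chloride | ClC(=O)C[C@H](Oc1cc(OCc2ccccc2)cc(OCc2ccccc2)c1-c1c(OCc2ccccc2)cc(OCc2ccccc2)c2c(=O)cc(-c3ccc(OCc4ccccc4)cc3)oc12)c1ccc(OCc2ccccc2)cc1
F13 | step 13 | tert-butyl (E)-3-(3,5-bis(benzyloxy)-2-{5,7-bis(benzyloxy)-2-[4-(benzyloxy)phenyl]-4-oxo-4H-chromen-8-yl}phenoxy)acrylate | CC(C)(C)OC(=O)/C=C/Oc1cc(OCc2ccccc2)cc(OCc2ccccc2)c1-c1c(OCc2ccccc2)cc(OCc2ccccc2)c2c(=O)cc(-c3ccc(OCc4ccccc4)cc3)oc12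
F14 | step 13 | (E)-3-(3,5-bis(benzyloxy)-2-{5,7-bis(benzyloxy)-2-[4-(benzyloxy)phenyl]-4-oxo-4H-chromen-8-yl}phenoxy)acrylic acid | OC(=O)/C=C/Oc1cc(OCc2ccccc2)cc(OCc2ccccc2)c1-c1c(OCc2ccccc2)cc(OCc2ccccc2)c2c(=O)cc(-c3ccc(OCc4ccccc4)cc3)oc12
F15 | step 13 | (E)-3-(3,5-bis(benzyloxy)-2-{5,7-bis(benzyloxy)-2-[4-(benzyloxy)phenyl]-4-oxo-4H-chromen-8-yl}phenoxy)acryloyl chloride | ClC(=O)/C=C/Oc1cc(OCc2ccccc2)cc(OCc2ccccc2)c1-c1c(OCc2ccccc2)cc(OCc2ccccc2)c2c(=O)cc(-c3ccc(OCc4ccccc4)cc3)oc12
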